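**Retrosynthetic overview**
- The target comes from its 2',4'-di-O-benzyl ether; the C5 prenyl group comes from an aromatic Claisen shift of a 4-O-(1,1-dimethylallyl) ether, where C5 is the only free ortho carbon.
- The furan ring is the only ring built (both benzene rings are bought). It closes last, by an acid cascade on a 1,2-diaryl-3,3-dimethoxypropan-1-one: MOM loss, phenol onto ketone, dehydration, acetal to CHO. The 2,6-dioxygenated ring is symmetric, so either phenol gives the same benzofuran.
- Key C3–C3a bond: oxidative 1,2-aryl shift of a chalcone. Trivalent iodine turns the ketone α-carbon into an enolonium equivalent, and the electron-rich aryl carbon (itself a nucleophile) migrates onto it. This sets the 2-aryl and 3-formyl groups in one operation.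
- The chalcone comes from a Claisen–Schmidt condensation of 4-methoxy-2,6-bis(methoxymethoxy)benzaldehyde (from 5-methoxyresorcinol by MOM protection and directed ortho-lithiation/formylation) with 2,4-bis(benzyloxy)acetophenone.

Assumption: the target has no stereocentre and no stereogenic double bond, so it is achiral and "single enantiomer" means this one compound; the only stereo-element controlled in the route is the E-alkene of chalcone 7.

**Route**

Step 1
Reactants: 1 5-methoxyresorcinol
Product: 2 1-methoxy-3,5-bis(methoxymethoxy)benzene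
Conditions: MOMCl (2.5 equiv), K2CO3, acetone, 0 °C → rt
Reagents that add atoms: chloromethyl methyl ether (MOMCl), COCCl
Why: Williamson-type O-alkylation of both phenols (MOM protection) gives acetal ethers that survive base and organolithium and direct the next lithiation; no stereocentre is formed.

Step 2
Reactants: 2 1-methoxy-3,5-bis(methoxymethoxy)benzene
Product: 4 4-methoxy-2,6-bis(methoxymethoxy)benzaldehyde, via aryllithium 3 (not isolated)
Conditions: n-BuLi, TMEDA, THF, 0 °C; then DMF, 0 °C → rt; H2O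
Reagents that add atoms: N,N-dimethylformamide, CN(C)C=O; n-butyllithium, [Li]CCCC (lithium of intermediate 3 only)
Why: Directed ortho-metalation takes the C–H flanked by the two chelating OMOM groups (stronger directors than OMe) and DMF formylation of the aryllithium gives the symmetric aldehyde; no stereocentre is formed.

Step 3
Reactants: 5 1-(2,4-dihydroxyphenyl)ethan-1-one (2',4'-dihydroxyacetophenone)
Product: 6 1-[2,4-bis(benzyloxy)phenyl]ethan-1-one
Conditions: BnBr (2.4 equiv), K2CO3, DMF, 70 °C
Reagents that add atoms: benzyl bromide, BrCc1ccccc1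
Why: Williamson etherification gives benzyl ethers that are stable to KOH, trivalent iodine and TsOH, and that keep the 2'-oxygen from closing onto the later acetal (isoflavone pathway); no stereocentre is formed.

Step 4
Reactants: 4 4-methoxy-2,6-bis(methoxymethoxy)benzaldehyde; 6 1-[2,4-bis(benzyloxy)phenyl]ethan-1-one
Product: 7 (E)-1-[2,4-bis(benzyloxy)phenyl]-3-[4-methoxy-2,6-bis(methoxymethoxy)phenyl]prop-2-en-1-one
Conditions: KOH (3 equiv), EtOH/H2O, rt → 40 °C
Reagents that add atoms: none
Why: Claisen–Schmidt aldol condensation of a methyl ketone with a non-enolisable aldehyde, where E1cB dehydration gives only the thermodynamically favoured E-enone; no stereocentre is formed.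

Step 5
Reactants: 7 (E)-1-[2,4-bis(benzyloxy)phenyl]-3-[4-methoxy-2,6-bis(methoxymethoxy)phenyl]prop-2-en-1-one
Product: 9 rac-1-[2,4-bis(benzyloxy)phenyl]-3,3-dimethoxy-2-[4-methoxy-2,6-bis(methoxymethoxy)phenyl]propan-1-one, via α-iodanyl β-methoxy ketone 8 (not isolated)
Conditions: PhI(OH)OTs (1.2 equiv), MeOH, rt
Reagents that add atoms: methanol, CO; [hydroxy(tosyloxy)iodo]benzene, Cc1ccc(cc1)S(=O)(=O)OI(O)c1ccccc1 (iodine, phenyl, tosylate of intermediate 8 only)
Why: Hypervalent-iodine oxidative chalcone rearrangement: methanol adds at the benzylic carbon while trivalent iodine binds the ketone α-carbon, making it an enolonium equivalent onto which the electron-rich trialkoxyphenyl ring migrates (phenonium 1,2-aryl shift, reductive loss of PhI), and the resulting oxocarbenium ion is trapped as the dimethyl acetal; the new stereocentre is racemic and is erased at aromatisation in step 6.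

Step 6
Reactants: 9 rac-1-[2,4-bis(benzyloxy)phenyl]-3,3-dimethoxy-2-[4-methoxy-2,6-bis(methoxymethoxy)phenyl]propan-1-one
Product: 12 2-[2,4-bis(benzyloxy)phenyl]-4-hydroxy-6-methoxy-1-benzofuran-3-carbaldehyde, via diphenol keto acetal 10 (not isolated), via cyclic methyl acetal 11 (not isolated)
Conditions: p-TsOH·H2O (0.2 equiv), MeOH, 40 °C; concentrate; p-TsOH·H2O (1.1 equiv), (CF3)2CHOH, rt
Reagents that add atoms: water, O (oxygen of the aldehyde)
Why: Acidic methanolysis removes both MOM groups (formaldehyde is trapped as dimethoxymethane), then strong acid in the ionising fluoro-alcohol reopens the kinetic cyclic acetal and drives phenol-onto-ketone cyclodehydration (furan closure) with acetal hydrolysis, which is the known way to steer this intermediate to the 2-aryl-3-formylbenzofuran and not the 3-aroyl isomer; the symmetric ring makes both phenols equivalent and aromatisation removes the stereocentre.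

Step 7
Reactants: 13 2-methylbut-3-en-2-ol
Product: 15 2-methylbut-3-en-2-yl 2-methylpropyl carbonate, via lithium alkoxide 14 (not isolated)
Conditions: n-BuLi, THF, −78 → 0 °C; then iBuOCOCl, 0 °C → rt
Reagents that add atoms: isobutyl chloroformate, CC(C)COC(=O)Cl; n-butyllithium, [Li]CCCC (lithium of intermediate 14 only)
Why: O-acylation of the tertiary lithium alkoxide with a chloroformate gives the allylic carbonate cleanly where amine-base acylation of a tertiary alcohol is sluggish; no stereocentre is formed.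

Step 8
Reactants: 12 2-[2,4-bis(benzyloxy)phenyl]-4-hydroxy-6-methoxy-1-benzofuran-3-carbaldehyde; 15 2-methylbut-3-en-2-yl 2-methylpropyl carbonate
Product: 16 2-[2,4-bis(benzyloxy)phenyl]-6-methoxy-4-[(2-methylbut-3-en-2-yl)oxy]-1-benzofuran-3-carbaldehyde
Conditions: Pd(PPh3)4 (5 mol %), THF, 0 °C → rt
Reagents that add atoms: none
Why: Tsuji–Trost allylic etherification: zerovalent palladium ionises the carbonate with loss of CO2, the isobutoxide formed deprotonates the only free phenol, and the phenoxide attacks the 1,1-dimethylallyl palladium complex at its more substituted end under kinetic low-temperature control to give the tertiary ether; no stereocentre is formed.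

Step 9
Reactants: 16 2-[2,4-bis(benzyloxy)phenyl]-6-methoxy-4-[(2-methylbut-3-en-2-yl)oxy]-1-benzofuran-3-carbaldehyde
Product: 17 2-[2,4-bis(benzyloxy)phenyl]-4-hydroxy-6-methoxy-5-(3-methylbut-2-en-1-yl)-1-benzofuran-3-carbaldehyde
Conditions: PhMe, 110 °C, sealed tube
Reagents that add atoms: none
Why: Aromatic Claisen [3,3] rearrangement, accelerated by the gem-dimethyl group, can only deliver to C5 (the other ortho carbon is the ring-fusion carbon C3a) and the allyl inversion turns the 1,1-dimethylallyl ether into the linear prenyl group after re-aromatisation; no stereocentre is formed.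

Step 10
Reactants: 17 2-[2,4-bis(benzyloxy)phenyl]-4-hydroxy-6-methoxy-5-(3-methylbut-2-en-1-yl)-1-benzofuran-3-carbaldehyde
Product: 18 2-(2,4-dihydroxyphenyl)-4-hydroxy-6-methoxy-5-(3-methylbut-2-en-1-yl)-1-benzofuran-3-carbaldehyde
Conditions: BCl3 (5 equiv), C6HMe5 (6 equiv), CH2Cl2, −78 °C; then H2O
Reagents that add atoms: none
Why: Lewis-acid debenzylation of aryl benzyl ethers with pentamethylbenzene as a non-basic cation scavenger (Friedel–Crafts capture of the benzyl cation) runs at −78 °C, where the prenyl alkene, the methyl ether and the aldehyde are left alone; no stereocentre is formed.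

**Compound list**
1 | 5-methoxyresorcinol (5-methoxybenzene-1,3-diol) | COc1cc(O)cc(O)c1 | starting material
2 | 1-methoxy-3,5-bis(methoxymethoxy)benzene | COCOc1cc(OC)cc(OCOC)c1 | intermediate
3 | [4-methoxy-2,6-bis(methoxymethoxy)phenyl]lithium | [Li]c1c(OCOC)cc(OC)cc1OCOC | intermediate (not isolated)
4 | 4-methoxy-2,6-bis(methoxymethoxy)benzaldehyde | COCOc1cc(OC)cc(OCOC)c1C=O | intermediate
5 | 1-(2,4-dihydroxyphenyl)ethan-1-one | CC(=O)c1ccc(O)cc1O | starting material
6 | 1-[2,4-bis(benzyloxy)phenyl]ethan-1-one | CC(=O)c1ccc(OCc2ccccc2)cc1OCc1ccccc1 | intermediate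
7 | (E)-1-[2,4-bis(benzyloxy)phenyl]-3-[4-methoxy-2,6-bis(methoxymethoxy)phenyl]prop-2-en-1-one | COCOc1cc(OC)cc(OCOC)c1/C=C/C(=O)c1ccc(OCc2ccccc2)cc1OCc1ccccc1 | intermediate
8 | 1-[2,4-bis(benzyloxy)phenyl]-3-methoxy-3-[4-methoxy-2,6-bis(methoxymethoxy)phenyl]-2-[phenyl(tosyloxy)-λ3-iodanyl]propan-1-one (racemic diastereomer mixture) | COC(c1c(OCOC)cc(OC)cc1OCOC)C(C(=O)c1ccc(OCc2ccccc2)cc1OCc1ccccc1)I(c1ccccc1)OS(=O)(=O)c1ccc(C)cc1 | intermediate (not isolated)
9 | rac-1-[2,4-bis(benzyloxy)phenyl]-3,3-dimethoxy-2-[4-methoxy-2,6-bis(methoxymethoxy)phenyl]propan-1-one | COCOc1cc(OC)cc(OCOC)c1C(C(OC)OC)C(=O)c1ccc(OCc2ccccc2)cc1OCc1ccccc1 | intermediate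
10 | rac-1-[2,4-bis(benzyloxy)phenyl]-2-(2,6-dihydroxy-4-methoxyphenyl)-3,3-dimethoxypropan-1-one | COC(OC)C(C(=O)c1ccc(OCc2ccccc2)cc1OCc1ccccc1)c1c(O)cc(OC)cc1O | intermediate (not isolated)
11 | [2,4-bis(benzyloxy)phenyl](4-hydroxy-2,6-dimethoxy-2,3-dihydro-1-benzofuran-3-yl)methanone (racemic diastereomer mixture) | COC1Oc2cc(OC)cc(O)c2C1C(=O)c1ccc(OCc2ccccc2)cc1OCc1ccccc1 | intermediate (not isolated)
12 | 2-[2,4-bis(benzyloxy)phenyl]-4-hydroxy-6-methoxy-1-benzofuran-3-carbaldehyde | COc1cc(O)c2c(C=O)c(-c3ccc(OCc4ccccc4)cc3OCc3ccccc3)oc2c1 | intermediate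
13 | 2-methylbut-3-en-2-ol | CC(C)(O)C=C | starting material
14 | lithium 2-methylbut-3-en-2-olate | [Li]OC(C)(C)C=C | intermediate (not isolated)
15 | 2-methylbut-3-en-2-yl 2-methylpropyl carbonate | CC(C)COC(=O)OC(C)(C)C=C | intermediate
16 | 2-[2,4-bis(benzyloxy)phenyl]-6-methoxy-4-[(2-methylbut-3-en-2-yl)oxy]-1-benzofuran-3-carbaldehyde | COc1cc(OC(C)(C)C=C)c2c(C=O)c(-c3ccc(OCc4ccccc4)cc3OCc3ccccc3)oc2c1 | intermediate
17 | 2-[2,4-bis(benzyloxy)phenyl]-4-hydroxy-6-methoxy-5-(3-methylbut-2-en-1-yl)-1-benzofuran-3-carbaldehyde | COc1cc2oc(-c3ccc(OCc4ccccc4)cc3OCc3ccccc3)c(C=O)c2c(O)c1CC=C(C)C | intermediate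
18 | 2-(2,4-dihydroxyphenyl)-4-hydroxy-6-methoxy-5-(3-methylbut-2-en-1-yl)-1-benzofuran-3-carbaldehyde (ebenfuran III, achiral) | COc1cc2oc(-c3ccc(O)cc3O)c(C=O)c2c(O)c1CC=C(C)C | target

**Step count**
Total steps: 10 (nine on the carbon skeleton plus step 7, which prepares the allylic carbonate).
Longest linear sequence: 8 (steps 1, 2, 4, 5, 6, 8, 9, 10).

**Three steps most likely to fail, with fallbacks**

Step 5. The trivalent-iodine reagent may attack the free, very nucleophilic CH positions of the trialkoxy ring (aryliodonium formation) instead of the enone, and the TsOH released may strip a MOM group and expose an oxidisable phenol. The fallback sets out from 7 and comes back at 12, and it replaces the electrophilic oxidant by a nucleophilic one. Weitz–Scheffer epoxidation of 7 (H2O2, NaOH, MeOH/THF, 0 °C) gives the racemic trans-epoxy ketone [2,4-bis(benzyloxy)phenyl]{3-[4-methoxy-2,6-bis(methoxymethoxy)phenyl]oxiran-2-yl}methanone F1. BF3·OEt2 (CH2Cl2, −40 °C) opens the epoxide at the benzylic carbon and a 1,2-aroyl shift (House–Meinwald rearrangement) gives the keto aldehyde 3-[2,4-bis(benzyloxy)phenyl]-2-[4-methoxy-2,6-bis(methoxymethoxy)phenyl]-3-oxopropanal F2. F2 has the same carbon skeleton and oxidation pattern as 9 and is taken through the acid treatment of step 6 to give 12.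

Step 8. The 4-OH is hindered and hydrogen-bonded to the peri formyl group. If the phenoxide attacks the primary end of the allyl palladium complex, the linear O-prenyl ether forms, and its Claisen product is the wrong (1,1-dimethylallyl) isomer. The fallback sets out from 12 and comes back at 16, and it builds the tertiary ether through a propargyl cation equivalent that can only react at the tertiary carbon. Treatment of 12 with 3-chloro-3-methylbut-1-yne, DBU and catalytic CuCl2 (MeCN, 0 °C) gives the propargyl ether 2-[2,4-bis(benzyloxy)phenyl]-6-methoxy-4-[(2-methylbut-3-yn-2-yl)oxy]-1-benzofuran-3-carbaldehyde F3. Semihydrogenation (H2, Pd/CaCO3 poisoned with Pb(OAc)2, quinoline, EtOAc, rt) then gives 16.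

Step 10. BCl3 and the HCl it releases can add to the prenyl double bond or close it onto the neighbouring 4-OH to give a 2,2-dimethylchroman. The fallback sets out from 12 and comes back at 18, and it moves the debenzylation ahead of the prenyl chemistry so that the final deprotection uses fluoride.
- Hydrogenolysis of 12 (H2, Pd/C, EtOAc, rt) gives the triphenol 2-(2,4-dihydroxyphenyl)-4-hydroxy-6-methoxy-1-benzofuran-3-carbaldehyde F4.
- The two resorcinol hydroxyls are silylated in preference to the hydrogen-bonded 4-OH (TBSCl 2.1 equiv, imidazole, DMF, 0 °C) to give 2-[2,4-bis(tert-butyldimethylsilyloxy)phenyl]-4-hydroxy-6-methoxy-1-benzofuran-3-carbaldehyde F5. This selectivity is the uncertain point of the fallback.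
- Etherification with 15 as in step 8 gives 2-[2,4-bis(tert-butyldimethylsilyloxy)phenyl]-6-methoxy-4-[(2-methylbut-3-en-2-yl)oxy]-1-benzofuran-3-carbaldehyde F6.
- Claisen rearrangement as in step 9 gives 2-[2,4-bis(tert-butyldimethylsilyloxy)phenyl]-4-hydroxy-6-methoxy-5-(3-methylbut-2-en-1-yl)-1-benzofuran-3-carbaldehyde F7.
- TBAF buffered with AcOH (THF, 0 °C) then gives 18.

**Further compounds**
F1 | step 5 | rac-trans-[2,4-bis(benzyloxy)phenyl]{3-[4-methoxy-2,6-bis(methoxymethoxy)phenyl]oxiran-2-yl}methanone (one enantiomer drawn) | O=C(c1ccc(OCc2ccccc2)cc1OCc1ccccc1)[C@H]1O[C@@H]1c1c(OCOC)cc(OC)cc1OCOC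
F2 | step 5 | rac-3-[2,4-bis(benzyloxy)phenyl]-2-[4-methoxy-2,6-bis(methoxymethoxy)phenyl]-3-oxopropanal | O=CC(c1c(OCOC)cc(OC)cc1OCOC)C(=O)c1ccc(OCc2ccccc2)cc1OCc1ccccc1
F3 | step 8 | 2-[2,4-bis(benzyloxy)phenyl]-6-methoxy-4-[(2-methylbut-3-yn-2-yl)oxy]-1-benzofuran-3-carbaldehyde | COc1cc(OC(C)(C)C#C)c2c(C=O)c(-c3ccc(OCc4ccccc4)cc3OCc3ccccc3)oc2c1
F4 | step 10 | 2-(2,4-dihydroxyphenyl)-4-hydroxy-6-methoxy-1-benzofuran-3-carbaldehyde | COc1cc(O)c2c(C=O)c(-c3ccc(O)cc3O)oc2c1
F5 | step 10 | 2-[2,4-bis(tert-butyldimethylsilyloxy)phenyl]-4-hydroxy-6-methoxy-1-benzofuran-3-carbaldehyde | COc1cc(O)c2c(C=O)c(-c3ccc(O[Si](C)(C)C(C)(C)C)cc3O[Si](C)(C)C(C)(C)C)oc2c1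
F6 | step 10 | 2-[2,4-bis(tert-butyldimethylsilyloxy)phenyl]-6-methoxy-4-[(2-methylbut-3-en-2-yl)oxy]-1-benzofuran-3-carbaldehyde | COc1cc(OC(C)(C)C=C)c2c(C=O)c(-c3ccc(O[Si](C)(C)C(C)(C)C)cc3O[Si](C)(C)C(C)(C)C)oc2c1
F7 | step 10 | 2-[2,4-bis(tert-butyldimethylsilyloxy)phenyl]-4-hydroxy-6-methoxy-5-(3-methylbut-2-en-1-yl)-1-benzofuran-3-carbaldehyde | COc1cc2oc(-c3ccc(O[Si](C)(C)C(C)(C)C)cc3O[Si](C)(C)C(C)(C)C)c(C=O)c2c(O)c1CC=C(C)C
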